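The oxolane ring (O1, C2, C3, C4, C5) is cut at C2–C3 and C4–C5. The feature exploited is that C2–O1–C5 is the carbonyl ylide of a 4-oxygenated benzaldehyde, while the trans C3–C4 pair, carrying C9 as an ester on C3 and the C7' carbinol on C4, is an (E)-γ-silyloxy enoate. One (3+2) cycloaddition closes the ring, makes both C–C bonds and sets C2, C3 and C4 under control of C7'. The precursors are a labile silylmethyl α-chloro ether, with the phenol as an allyl ether so that no hydrogenolysis is needed beside the benzylic acetate, and the enoate made from (R)-4-methoxymandelic acid.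

Key step: step 5

Numbering used in all names: O1, C2 (aryl), C3 (bears C9), C4 (bears C7'), C5 (CH2).

Assumption: (R)-4-methoxymandelic acid and 4-(allyloxy)benzaldehyde are taken as commercial; the carbinol carbon keeps its spatial arrangement from 1 to 14, and its descriptor changes from R to S in step 3 only because the CIP priorities change.

Step 1
Reactants: 1 (R)-2-hydroxy-2-(4-methoxyphenyl)acetic acid
Product: 2 methyl (R)-2-hydroxy-2-(4-methoxyphenyl)acetate
Conditions: MeI, KHCO3, DMF, rt
Reagents that add atoms: iodomethane, CI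
Why: SN2 O-methylation of the potassium carboxylate by iodomethane is selective over the far less acidic benzylic hydroxyl, and the weakly basic conditions leave the stereocentre untouched.

Step 2
Reactants: 2 methyl (R)-2-hydroxy-2-(4-methoxyphenyl)acetate
Product: 3 methyl (R)-2-(4-methoxyphenyl)-2-[(triisopropylsilyl)oxy]acetate
Conditions: TIPSOTf, 2,6-lutidine, CH2Cl2, 0 °C → rt
Reagents that add atoms: triisopropylsilyl trifluoromethanesulfonate, CC(C)[Si](C(C)C)(C(C)C)OS(=O)(=O)C(F)(F)F
Why: Silyl triflate silylation of a secondary alcohol, buffered by 2,6-lutidine, installs the bulky, fluoride-resistant triisopropylsilyl ether without touching any bond at the stereocentre.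

Step 3
Reactants: 3 methyl (R)-2-(4-methoxyphenyl)-2-[(triisopropylsilyl)oxy]acetate
Product: 5 methyl (S,E)-4-(4-methoxyphenyl)-4-[(triisopropylsilyl)oxy]but-2-enoate, via silyloxy aldehyde 4 (not isolated)
Conditions: i-Bu2AlH (1.1 equiv), toluene, −78 °C; then Ph3P=CHCO2Me, −78 °C → rt
Reagents that add atoms: methyl (triphenylphosphoranylidene)acetate, COC(=O)C=P(c1ccccc1)(c1ccccc1)c1ccccc1
Why: Partial ester reduction with i-Bu2AlH stops at the aluminium hemiacetal at −78 °C, and the aldehyde released on warming is trapped at once by the stabilised ylide in an (E)-selective Wittig olefination, so the enolisable α-aryl aldehyde never accumulates and the carbinol centre keeps its spatial arrangement.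

Step 4
Reactants: 6 4-(allyloxy)benzaldehyde; 7 (trimethylsilyl)methanol
Product: 8 chloro[4-(allyloxy)phenyl]methyl (trimethylsilyl)methyl ether (racemic, moisture-sensitive)
Conditions: HCl (g), MgSO4, CH2Cl2, 0 °C; filter, concentrate, use crude at once
Reagents that add atoms: hydrogen chloride, Cl
Why: In this classical α-chloro ether synthesis the hemiacetal of aldehyde and alcohol is converted by HCl, through the aryl-stabilised oxocarbenium ion, into the chloride while MgSO4 binds the water; the racemic centre does not matter because it becomes planar in the ylide.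

Step 5
Reactants: 5 methyl (S,E)-4-(4-methoxyphenyl)-4-[(triisopropylsilyl)oxy]but-2-enoate; 8 chloro[4-(allyloxy)phenyl]methyl (trimethylsilyl)methyl ether
Product: 10 methyl (2R,3R,4R)-2-[4-(allyloxy)phenyl]-4-[(S)-(4-methoxyphenyl)(triisopropylsilyloxy)methyl]oxolane-3-carboxylate, via carbonyl ylide 9 (not isolated)
Conditions: CsF (4 equiv), MeCN, 0 °C → rt; 8 (2.5 equiv) added slowly
Reagents that add atoms: none
Why: Loss of chloride from 8 and attack of fluoride on silicon (a 1,3-elimination) release the non-stabilised carbonyl ylide 9, which adds to the electron-poor alkene of 5 in a concerted, asynchronous (3+2) cycloaddition, the reaction type known for silylmethyl α-chloro ethers with acrylates, fumarates and enones. The oxolane ring is closed in this intermolecular [4π+2π] mode, C4–C5 and C2–C3 forming suprafacially in one transition state, so no separate cyclisation is involved. The unsubstituted, more nucleophilic CH2 terminus (C5) bonds to the β-carbon C4 and the aryl-stabilised terminus (C2) to C3; this regiochemistry is secured because the ester is the only acceptor group, C7' being a silyl-protected carbinol. C4 is set by C7': in the Felkin-type conformer with the C7' hydrogen near the alkene plane and the bulky silyloxy group anti to the incoming C5, the open face leads to the (4R,7'S) pair. C3 follows from C4, since suprafacial addition turns the (E)-geometry into the 3,4-trans relationship. C2 is set by the exo approach in which the aryl group, outward on the ylide, avoids the ester and ends 2,3-trans; this is the least secure selectivity, and any 2,3-cis isomer is to be removed by chromatography at this stage.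

Step 6
Reactants: 10 methyl (2R,3R,4R)-2-[4-(allyloxy)phenyl]-4-[(S)-(4-methoxyphenyl)(triisopropylsilyloxy)methyl]oxolane-3-carboxylate
Product: 11 {(2R,3S,4R)-2-[4-(allyloxy)phenyl]-4-[(S)-(4-methoxyphenyl)(triisopropylsilyloxy)methyl]oxolan-3-yl}methanol
Conditions: LiAlH4, THF, 0 °C
Reagents that add atoms: none
Why: Hydride reduction of the ester with LiAlH4 gives the C9 primary alcohol while the silyl ether, the allyl aryl ether and the benzylic ring ether are inert, and the cold, non-enolising conditions leave C3 unchanged (its descriptor becomes S by CIP priority only).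

Step 7
Reactants: 11 {(2R,3S,4R)-2-[4-(allyloxy)phenyl]-4-[(S)-(4-methoxyphenyl)(triisopropylsilyloxy)methyl]oxolan-3-yl}methanol
Product: 12 (S)-{(2R,3S,4R)-2-[4-(allyloxy)phenyl]-3-(hydroxymethyl)oxolan-4-yl}(4-methoxyphenyl)methanol
Conditions: Bu4NF, THF, rt → 40 °C
Reagents that add atoms: none
Why: Fluoride-driven cleavage of the Si–O bond (silyl ether deprotection) frees the C7' hydroxyl without breaking the C7'–O bond, so the configuration is retained.

Step 8
Reactants: 12 (S)-{(2R,3S,4R)-2-[4-(allyloxy)phenyl]-3-(hydroxymethyl)oxolan-4-yl}(4-methoxyphenyl)methanol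
Product: 13 {(2R,3S,4R)-4-[(S)-acetoxy(4-methoxyphenyl)methyl]-2-[4-(allyloxy)phenyl]oxolan-3-yl}methyl acetate
Conditions: Ac2O, pyridine, DMAP (cat.), CH2Cl2, 0 °C → rt
Reagents that add atoms: acetic anhydride, CC(=O)OC(C)=O
Why: Acylation of the primary and the secondary benzylic hydroxyl with acetic anhydride under nucleophilic catalysis by 4-(dimethylamino)pyridine forms both acetates at oxygen, with no C–O bond broken and hence no change at C7'.

Step 9
Reactants: 13 {(2R,3S,4R)-4-[(S)-acetoxy(4-methoxyphenyl)methyl]-2-[4-(allyloxy)phenyl]oxolan-3-yl}methyl acetate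
Product: 14 {(2R,3S,4R)-4-[(S)-acetoxy(4-methoxyphenyl)methyl]-2-(4-hydroxyphenyl)oxolan-3-yl}methyl acetate (CNP0231272.1)
Conditions: Pd(PPh3)4 (5 mol %), morpholine, THF, rt
Reagents that add atoms: none
Why: In this Tsuji–Trost-type deallylation Pd(PPh3)4 (zerovalent palladium) ionises only the allyl aryl ether to a π-allyl complex and the phenoxide, morpholine captures the allyl group, and the alkyl acetate, the 4-methoxybenzylic acetate and the benzylic ring ether are left alone under these neutral, non-reductive conditions.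

Compound list
1 | (R)-2-hydroxy-2-(4-methoxyphenyl)acetic acid, (R)-4-methoxymandelic acid | COc1ccc([C@@H](O)C(=O)O)cc1 | starting material
2 | methyl (R)-2-hydroxy-2-(4-methoxyphenyl)acetate | COc1ccc([C@@H](O)C(=O)OC)cc1 | intermediate
3 | methyl (R)-2-(4-methoxyphenyl)-2-[(triisopropylsilyl)oxy]acetate | COc1ccc([C@@H](O[Si](C(C)C)(C(C)C)C(C)C)C(=O)OC)cc1 | intermediate
4 | (R)-2-(4-methoxyphenyl)-2-[(triisopropylsilyl)oxy]acetaldehyde, formed and consumed in the flask | COc1ccc([C@@H](O[Si](C(C)C)(C(C)C)C(C)C)C=O)cc1 | intermediate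
5 | methyl (S,E)-4-(4-methoxyphenyl)-4-[(triisopropylsilyl)oxy]but-2-enoate | COc1ccc([C@@H](O[Si](C(C)C)(C(C)C)C(C)C)/C=C/C(=O)OC)cc1 | intermediate
6 | 4-(allyloxy)benzaldehyde | C=CCOc1ccc(C=O)cc1 | starting material
7 | (trimethylsilyl)methanol | C[Si](C)(C)CO | starting material
8 | chloro[4-(allyloxy)phenyl]methyl (trimethylsilyl)methyl ether, racemic | C[Si](C)(C)COC(Cl)c1ccc(OCC=C)cc1 | intermediate
9 | carbonyl ylide of 4-(allyloxy)benzaldehyde with a CH2 terminus on oxygen, formed and consumed in the flask | [CH2-][O+]=Cc1ccc(OCC=C)cc1 | intermediate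
10 | methyl (2R,3R,4R)-2-[4-(allyloxy)phenyl]-4-[(S)-(4-methoxyphenyl)(triisopropylsilyloxy)methyl]oxolane-3-carboxylate, all-trans ring | COc1ccc([C@@H](O[Si](C(C)C)(C(C)C)C(C)C)[C@H]2CO[C@@H](c3ccc(OCC=C)cc3)[C@@H]2C(=O)OC)cc1 | intermediate
11 | {(2R,3S,4R)-2-[4-(allyloxy)phenyl]-4-[(S)-(4-methoxyphenyl)(triisopropylsilyloxy)methyl]oxolan-3-yl}methanol | COc1ccc([C@@H](O[Si](C(C)C)(C(C)C)C(C)C)[C@H]2CO[C@@H](c3ccc(OCC=C)cc3)[C@@H]2CO)cc1 | intermediate
12 | (S)-{(2R,3S,4R)-2-[4-(allyloxy)phenyl]-3-(hydroxymethyl)oxolan-4-yl}(4-methoxyphenyl)methanol | COc1ccc([C@@H](O)[C@H]2CO[C@@H](c3ccc(OCC=C)cc3)[C@@H]2CO)cc1 | intermediate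
13 | {(2R,3S,4R)-4-[(S)-acetoxy(4-methoxyphenyl)methyl]-2-[4-(allyloxy)phenyl]oxolan-3-yl}methyl acetate | COc1ccc([C@@H](OC(C)=O)[C@H]2CO[C@@H](c3ccc(OCC=C)cc3)[C@@H]2COC(C)=O)cc1 | intermediate
14 | {(2R,3S,4R)-4-[(S)-acetoxy(4-methoxyphenyl)methyl]-2-(4-hydroxyphenyl)oxolan-3-yl}methyl acetate | COc1ccc([C@@H](OC(C)=O)[C@H]2CO[C@@H](c3ccc(O)cc3)[C@@H]2COC(C)=O)cc1 | target

Total step count: 9. Longest linear sequence: 8 steps (steps 1, 2, 3, 5, 6, 7, 8, 9); the chloro ether branch is one step (step 4).

Steps most likely to fail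

Step 5. The ylide may be lost to oxirane closure or dimerisation before the hindered, only moderately activated enoate traps it. The addition may also discriminate poorly between the two alkene faces or between exo and endo placement of the aryl group. The fallback sets out from 5 and comes back at 11, and builds the same ring stepwise with one centre set at a time.
- Copper-catalysed conjugate addition of vinylmagnesium bromide (CuBr·SMe2, Me3SiCl, THF, −78 °C) to 5 should occur anti to the silyloxy group, as is usual for (E)-γ-silyloxy enoates, and give methyl (3R,4S)-3-ethenyl-4-(4-methoxyphenyl)-4-[(triisopropylsilyl)oxy]butanoate F1.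
- Ozonolysis with NaBH4 work-up and acid-catalysed lactonisation should give (R)-4-[(S)-(4-methoxyphenyl)(triisopropylsilyloxy)methyl]oxolan-2-one F2. Its carbonyl carbon is the later C2 and its ring oxygen is O1.
- Deprotonation with LiN(i-Pr)2 and hydroxymethylation with monomeric formaldehyde, on the face away from the C4 substituent, should give the trans lactone (3S,4R)-3-(hydroxymethyl)-4-[(S)-(4-methoxyphenyl)(triisopropylsilyloxy)methyl]oxolan-2-one F3, which carries C9.
- An excess of [4-(allyloxy)phenyl]lithium F4, made from 1-(allyloxy)-4-bromobenzene and n-BuLi at −78 °C, should open the lactone to the aryl ketone (2S,3R)-1-[4-(allyloxy)phenyl]-4-hydroxy-2-(hydroxymethyl)-3-[(S)-(4-methoxyphenyl)(triisopropylsilyloxy)methyl]butan-1-one F5.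
- NaBH4 should reduce this ketone to the triol (2S,3R)-1-[4-(allyloxy)phenyl]-2-(hydroxymethyl)-3-[(S)-(4-methoxyphenyl)(triisopropylsilyloxy)methyl]butane-1,4-diol F6, as a mixture at the new carbinol.
- Catalytic camphorsulfonic acid in CH2Cl2 then ionises the 4-alkoxybenzylic alcohol, and the C5 hydroxyl closes the five-membered ring reversibly, which should settle on the all-trans oxolane 11.

Step 4. The electron-rich chloro ether may form incompletely or be hydrolysed back by the water generated with it, leaving material unfit for ylide generation. The fallback sets out from 6 and 7 and comes back at 8, and avoids water in the chloride-forming step. Acid-catalysed acetalisation of 6 with two equivalents of 7 (TsOH cat., toluene, azeotropic removal of water) should give 1-(allyloxy)-4-{bis[(trimethylsilyl)methoxy]methyl}benzene F7. Acetyl chloride with a trace of ZnCl2 then exchanges one alkoxy group for chloride under anhydrous conditions and gives 8.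

Step 3. The reduction may run on to the primary alcohol, or the aluminium hemiacetal may collapse early. The carbinol configuration may also be eroded by enolisation of the α-aryl aldehyde. The fallback sets out from 3 and comes back at 5. Full reduction with LiBH4 in THF should give (R)-2-(4-methoxyphenyl)-2-[(triisopropylsilyl)oxy]ethan-1-ol F8. Oxidation of F8 with Dess–Martin periodinane in CH2Cl2 (NaHCO3 buffer) in the presence of methyl (triphenylphosphoranylidene)acetate then forms aldehyde 4 under non-basic conditions and traps it at once as 5.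

Further compounds
F1 | step 5 | methyl (3R,4S)-3-ethenyl-4-(4-methoxyphenyl)-4-[(triisopropylsilyl)oxy]butanoate | COc1ccc([C@@H](O[Si](C(C)C)(C(C)C)C(C)C)[C@@H](C=C)CC(=O)OC)cc1
F2 | step 5 | (R)-4-[(S)-(4-methoxyphenyl)(triisopropylsilyloxy)methyl]oxolan-2-one | COc1ccc([C@@H](O[Si](C(C)C)(C(C)C)C(C)C)[C@H]2COC(=O)C2)cc1
F3 | step 5 | (3S,4R)-3-(hydroxymethyl)-4-[(S)-(4-methoxyphenyl)(triisopropylsilyloxy)methyl]oxolan-2-one | COc1ccc([C@@H](O[Si](C(C)C)(C(C)C)C(C)C)[C@H]2COC(=O)[C@@H]2CO)cc1
F4 | step 5 | [4-(allyloxy)phenyl]lithium | [Li]c1ccc(OCC=C)cc1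
F5 | step 5 | (2S,3R)-1-[4-(allyloxy)phenyl]-4-hydroxy-2-(hydroxymethyl)-3-[(S)-(4-methoxyphenyl)(triisopropylsilyloxy)methyl]butan-1-one | COc1ccc([C@@H](O[Si](C(C)C)(C(C)C)C(C)C)[C@@H](CO)[C@@H](CO)C(=O)c2ccc(OCC=C)cc2)cc1
F6 | step 5 | (2S,3R)-1-[4-(allyloxy)phenyl]-2-(hydroxymethyl)-3-[(S)-(4-methoxyphenyl)(triisopropylsilyloxy)methyl]butane-1,4-diol, mixture at C1 | COc1ccc([C@@H](O[Si](C(C)C)(C(C)C)C(C)C)[C@@H](CO)[C@@H](CO)C(O)c2ccc(OCC=C)cc2)cc1
F7 | step 4 | 1-(allyloxy)-4-{bis[(trimethylsilyl)methoxy]methyl}benzene | C=CCOc1ccc(C(OC[Si](C)(C)C)OC[Si](C)(C)C)cc1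
F8 | step 3 | (R)-2-(4-methoxyphenyl)-2-[(triisopropylsilyl)oxy]ethan-1-ol | COc1ccc([C@@H](O[Si](C(C)C)(C(C)C)C(C)C)CO)cc1
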